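**Retrosynthetic overview**

- Feature: with the oxolane numbered O1, C2 (aryl), C3 (CH2O-stearoyl), C4 (CH2Ar), C5, the pair C4/C3 maps onto the α/β carbons of a γ-alkoxybutanolide. C5 is the lactone carbonyl carbon, the C3 carbinol carbon is the acetal carbon, C2 is an acyl-level carbon on the β-position, and the C4 benzyl group is an α-alkyl group.
- The ester and the O1–C2 bond are disconnected first (benzylic cycloetherification of a triol), and the triol is traced back to a keto lactone and then to a dithianyl lactone.
- The dithianyl lactone comes from three components in one flask: the lithiated dithiane of O-benzylvanillin (C2–C3 bond), (5R)-5-(l-menthyloxy)furan-2(5H)-one, and 4-benzyloxy-3-methoxybenzyl bromide (C4–CH2Ar bond).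
- Ring order: the butenolide ring is made first from furfural (step 5) as a chiral template and is opened by hydride in step 9; the oxolane, the only ring of the target made in the route, closes in step 10.

Key step: step 7

Remark: the hydroxybutenolide from furfural is racemic and the triol is carried on as a mixture of epimers at the benzylic carbinol carbon; the first centre is reset in step 6 and the second in step 10.

**Route**

Step 1
Reactants: 1 vanillin
Product: 2 4-benzyloxy-3-methoxybenzaldehyde
Conditions: BnBr, K2CO3, DMF, rt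
Reagents that add atoms: benzyl bromide, BrCc1ccccc1
Why: Williamson ether synthesis on the phenoxide, which protects the phenol as a benzyl ether that is stable to organolithium, hydride and mild acid.

Step 2
Reactants: 2 4-benzyloxy-3-methoxybenzaldehyde
Product: 3 2-(4-benzyloxy-3-methoxyphenyl)-1,3-dithiane
Conditions: HS(CH2)3SH, BF3·OEt2 (cat.), CH2Cl2, 0 °C → rt
Reagents that add atoms: propane-1,3-dithiol, SCCCS
Why: Lewis-acid-catalysed dithioacetalisation of the aryl aldehyde, which turns the formyl carbon into a site that can be deprotonated (umpolung).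

Step 3
Reactants: 2 4-benzyloxy-3-methoxybenzaldehyde
Product: 4 (4-benzyloxy-3-methoxyphenyl)methanol
Conditions: NaBH4, MeOH, 0 °C
Reagents that add atoms: none
Why: borohydride reduction of the aldehyde to the benzylic alcohol.

Step 4
Reactants: 4 (4-benzyloxy-3-methoxyphenyl)methanol
Product: 5 4-benzyloxy-3-methoxybenzyl bromide
Conditions: PBr3, Et2O, 0 °C; used freshly prepared
Reagents that add atoms: phosphorus tribromide, BrP(Br)Br
Why: bromination of the benzylic alcohol through its phosphite ester (SN2 displacement by bromide) under conditions that leave the aryl ethers intact.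

Step 5
Reactants: 6 furfural
Product: 7 5-hydroxyfuran-2(5H)-one (racemic)
Conditions: O2, hν (visible), rose bengal (cat.), MeOH, rt
Reagents that add atoms: dioxygen, O=O
Why: dye-sensitised photooxygenation, in which singlet oxygen adds [4+2] across the furan and methanolysis of the 2-formyl endoperoxide expels the formyl carbon as methyl formate to leave the hydroxybutenolide, whose hemiacetal centre is racemic and labile.

Step 6
Reactants: 7 5-hydroxyfuran-2(5H)-one, 8 (−)-menthol
Product: 9 (5R)-5-[(1R,2S,5R)-2-isopropyl-5-methylcyclohexyloxy]furan-2(5H)-one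
Conditions: p-TsOH (cat.), toluene, reflux with azeotropic removal of water; crystallisation from petroleum ether, mother liquor re-equilibrated with p-TsOH and recrystallised
Reagents that add atoms: none
Why: acid-catalysed acetalisation through the cyclic oxocarbenium ion gives both C5 epimers, which interconvert under acid, and the (5R) epimer is the one expected to crystallise, so the acetal stereocentre is set by crystallisation-induced diastereomer transformation under control of the menthyl group.

Step 7
Reactants: 3 2-(4-benzyloxy-3-methoxyphenyl)-1,3-dithiane, 9 (5R)-5-(l-menthyloxy)furan-2(5H)-one, 5 4-benzyloxy-3-methoxybenzyl bromide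
Product: 12 (3R,4R,5R)-3-(4-benzyloxy-3-methoxybenzyl)-4-[2-(4-benzyloxy-3-methoxyphenyl)-1,3-dithian-2-yl]-5-(l-menthyloxy)dihydrofuran-2(3H)-one, via lithiated dithiane 10 (not isolated), via lithium enolate 11 (not isolated)
Conditions: n-BuLi, THF, −78 °C; then 9, −78 °C; then 5, DMPU, −78 → −30 °C; aq. NH4Cl
Reagents that add atoms: none
Why: n-BuLi removes the C2–H of dithiane 3 to give the sulfur- and aryl-stabilised carbanion 10, an acyl-anion equivalent that adds in Michael fashion to C4 of butenolide 9 (the C2–C3 bond of the target oxolane) to give lithium enolate 11, which is C-alkylated by benzylic bromide 5 in an SN2 step (the C4–CH2Ar bond of the target). The closest known reaction type is the tandem conjugate addition–enolate alkylation of lithiated 2-aryl-1,3-dithianes on 5-alkoxyfuran-2(5H)-ones. No ring closes in this step. The lactone C4 centre is controlled by the C5 acetal centre, the nucleophile entering anti to the menthyloxy group, and the lactone C3 centre is controlled by the new bulky dithianyl group, the electrophile entering anti to it, so the 3,4-trans-4,5-trans (3R,4R,5R) lactone should result; these two centres become C3 and C4 of the oxolane, where the trans lactone corresponds to the 3,4-cis ether because the ring is later closed through the dithiane carbon. The step needs 1,4- over 1,2-addition and C-alkylation before retro-Michael loss of the dithiane anion; the soft delocalised 2-aryl dithiane anion and the unhindered β-carbon favour conjugate addition, and the reactive electron-rich benzylic bromide with DMPU at low temperature should secure fast C-alkylation.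

Step 8
Reactants: 12 dithianyl lactone
Product: 13 (3R,4R,5R)-4-(4-benzyloxy-3-methoxybenzoyl)-3-(4-benzyloxy-3-methoxybenzyl)-5-(l-menthyloxy)dihydrofuran-2(3H)-one
Conditions: HgO, BF3·OEt2, THF/H2O, rt
Reagents that add atoms: water, O
Why: thiophilic Hg(II)-promoted hydrolysis of the S,S-acetal (dethioketalisation) unmasks the aryl ketone, and the centre α to the new ketone already has the thermodynamically preferred trans,trans arrangement, so it should not be scrambled.

Step 9
Reactants: 13 keto lactone
Product: 14 (2R,3R)-2-[(4-benzyloxy-3-methoxyphenyl)(hydroxy)methyl]-3-(4-benzyloxy-3-methoxybenzyl)butane-1,4-diol (both carbinol epimers)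
Conditions: LiAlH4, THF, 0 °C → reflux; aqueous NaOH work-up
Reagents that add atoms: none
Why: exhaustive LiAlH4 reduction, in which the ketone gives the benzylic carbinol, the lactone carbonyl gives a primary alcohol, and the hemiacetal so set free collapses to an aldehyde that is reduced to the second primary alcohol with release of (−)-menthol; aldehyde reduction outruns enolisation, so the two stereocentres are retained.

Step 10
Reactants: 14 triol
Product: 15 [(2S,3R,4R)-2-(4-benzyloxy-3-methoxyphenyl)-4-(4-benzyloxy-3-methoxybenzyl)oxolan-3-yl]methanol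
Conditions: CSA (cat.), CH2Cl2, 0 °C → rt
Reagents that add atoms: none
Why: acid-catalysed SN1 cycloetherification, in which the benzylic carbinol ionises to the p-alkoxybenzyl cation and is captured 5-exo by the hydroxymethyl group on the benzyl-bearing carbon (the other hydroxymethyl could only give an oxetane); both carbinol epimers converge, and the reversible benzylic C–O bond formation places the aryl group trans to the C3 substituent, setting C2 as S.

Step 11
Reactants: 15 oxolane alcohol, 16 stearic acid
Product: 17 [(2S,3R,4R)-2-(4-benzyloxy-3-methoxyphenyl)-4-(4-benzyloxy-3-methoxybenzyl)oxolan-3-yl]methyl octadecanoate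
Conditions: DCC, DMAP (cat.), CH2Cl2, 0 °C → rt
Reagents that add atoms: none
Why: Steglich esterification of the only free hydroxyl group under neutral conditions that do not ionise the benzylic ether.

Step 12
Reactants: 17 dibenzyl stearate
Product: 18 [(2S,3R,4R)-2-(4-hydroxy-3-methoxyphenyl)-4-(4-hydroxy-3-methoxybenzyl)oxolan-3-yl]methyl octadecanoate (target, CNP0168412.1)
Conditions: H2 (1 atm), 10% Pd/C, EtOAc, rt, stopped after uptake of two equivalents
Reagents that add atoms: none
Why: catalytic hydrogenolysis of the two aryl benzyl ethers, which in a neutral aprotic solvent should be much faster than cleavage of the cyclic benzylic C2–O bond and leaves the ester and the three stereocentres untouched.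

**Compound list**

1 | vanillin | COc1cc(C=O)ccc1O | starting material
2 | 4-benzyloxy-3-methoxybenzaldehyde | COc1cc(C=O)ccc1OCc1ccccc1 | intermediate
3 | 2-(4-benzyloxy-3-methoxyphenyl)-1,3-dithiane | COc1cc(C2SCCCS2)ccc1OCc1ccccc1 | intermediate
4 | (4-benzyloxy-3-methoxyphenyl)methanol | COc1cc(CO)ccc1OCc1ccccc1 | intermediate
5 | 4-benzyloxy-3-methoxybenzyl bromide | COc1cc(CBr)ccc1OCc1ccccc1 | intermediate
6 | furfural | O=Cc1ccco1 | starting material
7 | 5-hydroxyfuran-2(5H)-one (racemic) | OC1OC(=O)C=C1 | intermediate
8 | (−)-menthol, (1R,2S,5R) | C[C@@H]1CC[C@H]([C@@H](C1)O)C(C)C | starting material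
9 | (5R)-5-(l-menthyloxy)furan-2(5H)-one | C[C@@H]1CC[C@H]([C@@H](C1)O[C@@H]1OC(=O)C=C1)C(C)C | intermediate
10 | 2-lithio-2-(4-benzyloxy-3-methoxyphenyl)-1,3-dithiane (not isolated) | COc1cc(C2([Li])SCCCS2)ccc1OCc1ccccc1 | intermediate
11 | lithium enolate of (4R,5R)-4-(2-aryl-1,3-dithian-2-yl)-5-(l-menthyloxy)dihydrofuran-2(3H)-one (not isolated) | C[C@@H]1CC[C@H]([C@@H](C1)O[C@@H]1OC(O[Li])=C[C@H]1C1(c2ccc(OCc3ccccc3)c(OC)c2)SCCCS1)C(C)C | intermediate
12 | (3R,4R,5R)-3-(4-benzyloxy-3-methoxybenzyl)-4-[2-(4-benzyloxy-3-methoxyphenyl)-1,3-dithian-2-yl]-5-(l-menthyloxy)dihydrofuran-2(3H)-one | C[C@@H]1CC[C@H]([C@@H](C1)O[C@@H]1OC(=O)[C@H](Cc2ccc(OCc3ccccc3)c(OC)c2)[C@H]1C1(c2ccc(OCc3ccccc3)c(OC)c2)SCCCS1)C(C)C | intermediate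
13 | (3R,4R,5R)-4-(4-benzyloxy-3-methoxybenzoyl)-3-(4-benzyloxy-3-methoxybenzyl)-5-(l-menthyloxy)dihydrofuran-2(3H)-one | C[C@@H]1CC[C@H]([C@@H](C1)O[C@@H]1OC(=O)[C@H](Cc2ccc(OCc3ccccc3)c(OC)c2)[C@H]1C(=O)c1ccc(OCc2ccccc2)c(OC)c1)C(C)C | intermediate
14 | (2R,3R)-2-[(4-benzyloxy-3-methoxyphenyl)(hydroxy)methyl]-3-(4-benzyloxy-3-methoxybenzyl)butane-1,4-diol (carbinol epimers) | OC[C@@H]([C@@H](Cc1ccc(OCc2ccccc2)c(OC)c1)CO)C(O)c1ccc(OCc2ccccc2)c(OC)c1 | intermediate
15 | [(2S,3R,4R)-2-(4-benzyloxy-3-methoxyphenyl)-4-(4-benzyloxy-3-methoxybenzyl)oxolan-3-yl]methanol | OC[C@H]1[C@@H](Cc2ccc(OCc3ccccc3)c(OC)c2)CO[C@@H]1c1ccc(OCc2ccccc2)c(OC)c1 | intermediate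
16 | stearic acid | CCCCCCCCCCCCCCCCCC(=O)O | starting material
17 | [(2S,3R,4R)-2-(4-benzyloxy-3-methoxyphenyl)-4-(4-benzyloxy-3-methoxybenzyl)oxolan-3-yl]methyl octadecanoate | CCCCCCCCCCCCCCCCCC(=O)OC[C@H]1[C@@H](Cc2ccc(OCc3ccccc3)c(OC)c2)CO[C@@H]1c1ccc(OCc2ccccc2)c(OC)c1 | intermediate
18 | [(2S,3R,4R)-2-(4-hydroxy-3-methoxyphenyl)-4-(4-hydroxy-3-methoxybenzyl)oxolan-3-yl]methyl octadecanoate | CCCCCCCCCCCCCCCCCC(=O)OC[C@H]1[C@@H](Cc2ccc(O)c(OC)c2)CO[C@@H]1c1ccc(O)c(OC)c1 | target

**Step count and risks**

Total step count: 12.
Longest linear sequence: 9 steps (1 → 2 → 4 → 5 → 12 → 13 → 14 → 15 → 17 → 18, that is steps 1, 3, 4, 7, 8, 9, 10, 11, 12).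

The three steps most likely to fail:

Step 7. The dithiane anion may attack the lactone carbonyl instead of the β-carbon, or C-alkylation of the crowded enolate may be so slow that the enolate reverts by retro-Michael reaction on warming. The fallback separates the two bond formations. Setting out from 3 and 9, the anion of 3 is added to 9 at −78 °C and the enolate is protonated cold with acetic acid in THF to give the conjugate adduct (4R,5R)-4-[2-(4-benzyloxy-3-methoxyphenyl)-1,3-dithian-2-yl]-5-(l-menthyloxy)dihydrofuran-2(3H)-one F1, which can be purified and freed of any 1,2-adduct. F1 is then deprotonated with LDA in THF at −78 °C and alkylated with 5 in the presence of DMPU, again anti to the dithianyl group, which comes back to the route at 12.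

Step 10. The benzylic cation may be trapped by the electron-rich benzyl ring (Friedel–Crafts closure to an aryltetralin) in competition with the hydroxyl group, or the trans selectivity at C2 may be incomplete if the closure is not reversible under conditions mild enough to avoid that side reaction. The fallback removes the benzyl groups before ring closure, so that the cation is reached as a p-quinone methide under nearly neutral conditions. Setting out from 14, hydrogenolysis (H2, Pd/C, EtOAc/EtOH) should give (2R,3R)-2-[hydroxy(4-hydroxy-3-methoxyphenyl)methyl]-3-(4-hydroxy-3-methoxybenzyl)butane-1,4-diol F2. Its p-hydroxybenzylic alcohol should ionise in dilute acetic acid in aqueous dioxane at rt to 40 °C and close to (+)-lariciresinol F3. Transesterification with vinyl stearate catalysed by immobilised Candida antarctica lipase B (2-methyl-2-butanol, 50 °C) should acylate only the primary aliphatic hydroxyl group and not the phenols, which comes back to the route at the target 18 and bypasses steps 11 and 12.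

Step 8. Hydrolysis of the hindered dithiane may be slow enough that cleavage of the menthyl acetal or epimerisation next to the new ketone competes. The fallback changes the order, so that the carbonyl is unmasked on a substrate without the acetal. Setting out from 12, LiAlH4 in THF should give (2R,3R)-2-[2-(4-benzyloxy-3-methoxyphenyl)-1,3-dithian-2-yl]-3-(4-benzyloxy-3-methoxybenzyl)butane-1,4-diol F4 with release of menthol. Alkylative dethioketalisation (MeI, CaCO3, aqueous MeCN, 40 °C) should give (2R,3R)-2-(4-benzyloxy-3-methoxybenzoyl)-3-(4-benzyloxy-3-methoxybenzyl)butane-1,4-diol F5, in equilibrium with its five-membered hemiketal. F5 is reduced at once with NaBH4 in MeOH, before the centre next to the ketone can epimerise, which comes back to the route at 14.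

**Further compounds**

F1 | step 7 | (4R,5R)-4-[2-(4-benzyloxy-3-methoxyphenyl)-1,3-dithian-2-yl]-5-(l-menthyloxy)dihydrofuran-2(3H)-one | C[C@@H]1CC[C@H]([C@@H](C1)O[C@@H]1OC(=O)C[C@H]1C1(c2ccc(OCc3ccccc3)c(OC)c2)SCCCS1)C(C)C
F2 | step 10 | (2R,3R)-2-[hydroxy(4-hydroxy-3-methoxyphenyl)methyl]-3-(4-hydroxy-3-methoxybenzyl)butane-1,4-diol (carbinol epimers) | OC[C@@H]([C@@H](Cc1ccc(O)c(OC)c1)CO)C(O)c1ccc(O)c(OC)c1
F3 | step 10 | (+)-lariciresinol | OC[C@H]1[C@@H](Cc2ccc(O)c(OC)c2)CO[C@@H]1c1ccc(O)c(OC)c1
F4 | step 8 | (2R,3R)-2-[2-(4-benzyloxy-3-methoxyphenyl)-1,3-dithian-2-yl]-3-(4-benzyloxy-3-methoxybenzyl)butane-1,4-diol | OC[C@@H]([C@@H](Cc1ccc(OCc2ccccc2)c(OC)c1)CO)C1(c2ccc(OCc3ccccc3)c(OC)c2)SCCCS1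
F5 | step 8 | (2R,3R)-2-(4-benzyloxy-3-methoxybenzoyl)-3-(4-benzyloxy-3-methoxybenzyl)butane-1,4-diol | OC[C@@H]([C@@H](Cc1ccc(OCc2ccccc2)c(OC)c1)CO)C(=O)c1ccc(OCc2ccccc2)c(OC)c1
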